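**Plan**

- Retrosynthesis: the three phenol protecting groups are removed first; ring C is then cut at O1–C8a and C4–C4a in one operation, giving a ring A aryne (C4a≡C8a) and an (S)-4-aryl-β-lactone. The C6–geranyl bond and the lactone acyl–oxygen bond are cut next.
- Enabling feature: ring C is only O1–C2–C3–C4, a 3-aryl-3-hydroxypropanoate unit, bridging the adjacent ring A carbons C8a and C4a. The C5 oxygen beside C4a makes the two aryne termini electronically different.
- Forward: ring A is built from phloroglucinol (silyl/MOM differentiation, directed lithiation–geranylation at C6, bromination, retro-Brook shift, triflation). Ring B enters as 4-hydroxybenzaldehyde and is carried to the β-lactone. Ring C forms last by aryne insertion, and acid then frees the phenols.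
- Stereochemistry: C2 is set by a Keck asymmetric allylation and carried with retention through lactonisation and ring expansion, because its C–O bond is never broken.

Key step: step 12

Remark on the chemistry: geranyl means (2E)-3,7-dimethylocta-2,6-dien-1-yl and ring atoms carry flavanone numbers (O1, C2, C3, C4, C4a, C5–C8, C8a). It is assumed that the 4-(tert-butoxycarbonyloxy)phenyl group leaves the β-lactone about as robust as its phenyl parent.

**Step 1**
Reactants: 1 phloroglucinol (benzene-1,3,5-triol)
Product: 2 5-(triisopropylsilyloxy)benzene-1,3-diol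
Conditions: 1 (3 equiv), TIPSCl (1 equiv), imidazole, DMF, 0 °C → rt
Reagents that add atoms: triisopropylsilyl chloride, CC(C)[Si](Cl)(C(C)C)C(C)C
Why: Statistical monosilylation (silyl ether formation) of a symmetrical triol, in which the excess of cheap, water-soluble 1 suppresses bis-silylation and is washed out.

**Step 2**
Reactants: 2 5-(triisopropylsilyloxy)benzene-1,3-diol
Product: 3 [3,5-bis(methoxymethoxy)phenoxy]triisopropylsilane
Conditions: MOMCl, iPr2NEt, CH2Cl2, 0 °C → rt
Reagents that add atoms: chloromethyl methyl ether, COCCl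
Why: O-Alkylation of both phenols with the chloromethyl ether (acetal protection) under amine base, which leaves the aryl silyl ether in place.

**Step 3**
Reactants: 3 [3,5-bis(methoxymethoxy)phenoxy]triisopropylsilane; 4 geranyl bromide
Product: 6 {4-[(2E)-3,7-dimethylocta-2,6-dien-1-yl]-3,5-bis(methoxymethoxy)phenoxy}triisopropylsilane, via aryllithium 5 (not isolated)
Conditions: n-BuLi, THF, 0 °C; CuI (10 mol %), 4, −78 °C → rt
Reagents that add atoms: none
Why: Directed ortho-metalation occurs at the carbon flanked by both methoxymethoxy groups, because the bulky silyloxy group neither coordinates lithium nor leaves its neighbours accessible, and copper-catalysed SN2 allylation of 5 then keeps the E alkene.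

**Step 4**
Reactants: 6 {4-geranyl-3,5-bis(methoxymethoxy)phenoxy}triisopropylsilane
Product: 7 4-geranyl-3,5-bis(methoxymethoxy)phenol
Conditions: TBAF, AcOH, THF, 0 °C
Reagents that add atoms: none
Why: Fluoride desilylation of the aryl silyl ether, buffered so that the electron-rich phenoxide is not left exposed, with acetals and alkenes inert.

**Step 5**
Reactants: 7 4-geranyl-3,5-bis(methoxymethoxy)phenol
Product: 8 2-bromo-4-geranyl-3,5-bis(methoxymethoxy)phenol
Conditions: NBS (1.0 equiv), CH2Cl2, −78 °C, dark
Reagents that add atoms: N-bromosuccinimide, O=C1CCC(=O)N1Br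
Why: Electrophilic aromatic bromination, in which the trioxygenated ring is far more nucleophilic than the trisubstituted alkenes, the two open positions are equivalent, and one equivalent of reagent at low temperature should stop at the monobromide ortho to the hydroxyl.

**Step 6**
Reactants: 8 2-bromo-4-geranyl-3,5-bis(methoxymethoxy)phenol
Product: 11 4-geranyl-3,5-bis(methoxymethoxy)-2-(trimethylsilyl)phenyl trifluoromethanesulfonate, via aryl trimethylsilyl ether 9 (not isolated), via lithium 2-silylphenoxide 10 (not isolated)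
Conditions: HMDS, THF, 65 °C, then evaporation; n-BuLi, THF, −100 → −78 °C; PhNTf2, −78 °C → rt
Reagents that add atoms: hexamethyldisilazane, C[Si](C)(C)N[Si](C)(C)C; N-phenylbis(trifluoromethanesulfonimide), O=S(=O)(N(c1ccccc1)S(=O)(=O)C(F)(F)F)C(F)(F)F
Why: O-Silylation, bromine–lithium exchange and retro-Brook rearrangement (1,3 O→C silyl shift driven by phenoxide formation) put silicon on carbon, and phenoxide 10 is triflated in the same flask by a mild triflyl donor that spares acetals and alkenes.

**Step 7**
Reactants: 12 4-hydroxybenzaldehyde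
Product: 13 tert-butyl 4-formylphenyl carbonate
Conditions: Boc2O, DMAP (5 mol %), MeCN, rt
Reagents that add atoms: di-tert-butyl dicarbonate, CC(C)(C)OC(=O)OC(=O)OC(C)(C)C
Why: DMAP-catalysed O-acylation of the phenol (carbonate formation), which also lowers the donor power of the ring B oxygen for the later lactone.

**Step 8**
Reactants: 13 tert-butyl 4-formylphenyl carbonate
Product: 14 tert-butyl 4-[(1S)-1-hydroxybut-3-en-1-yl]phenyl carbonate
Conditions: (S)-BINOL (20 mol %), Ti(OiPr)4 (10 mol %), 4 Å MS, allylSnBu3, CH2Cl2, −20 °C; aq. NaHCO3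
Reagents that add atoms: allyltributylstannane, C=CC[Sn](CCCC)(CCCC)CCCC
Why: Keck asymmetric allylation under neutral conditions that the carbonate tolerates, in which the titanium complex of (S)-BINOL should deliver the allyl group to the Si face of the aryl aldehyde and so set the S carbinol.

**Step 9**
Reactants: 14 tert-butyl 4-[(1S)-1-hydroxybut-3-en-1-yl]phenyl carbonate
Product: 16 tert-butyl 4-[(1S)-1-hydroxy-3-oxopropyl]phenyl carbonate, via secondary ozonide 15 (not isolated)
Conditions: O3, CH2Cl2, −78 °C; PPh3, −78 °C → rt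
Reagents that add atoms: ozone, [O-][O+]=O
Why: Ozonolysis with reductive work-up cleaves the terminal alkene through ozonide 15, while the deactivated aryl carbonate and the carbinol stereocenter are not touched.

**Step 10**
Reactants: 16 tert-butyl 4-[(1S)-1-hydroxy-3-oxopropyl]phenyl carbonate
Product: 17 (3S)-3-[4-(tert-butoxycarbonyloxy)phenyl]-3-hydroxypropanoic acid
Conditions: NaClO2, NaH2PO4, 2-methyl-2-butene, t-BuOH/H2O, 0 °C → rt
Reagents that add atoms: sodium chlorite, [Na+].[O-]Cl=O
Why: Pinnick oxidation converts the aldehyde to the acid without affecting the secondary alcohol or the carbonate, and the mildly acidic buffer avoids retro-aldol cleavage.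

**Step 11**
Reactants: 17 (3S)-3-[4-(tert-butoxycarbonyloxy)phenyl]-3-hydroxypropanoic acid
Product: 18 (4S)-4-[4-(tert-butoxycarbonyloxy)phenyl]oxetan-2-one
Conditions: PhSO2Cl, pyridine, 0 °C
Reagents that add atoms: none
Why: Carboxyl-activation lactonisation (sulfonyl chloride in pyridine), in which the β-hydroxyl attacks the activated acyl group in a 4-exo-trig substitution, so the carbinol C–O bond stays intact and the S configuration is retained, with low temperature guarding against decarboxylation.

**Step 12**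
Reactants: 11 4-geranyl-3,5-bis(methoxymethoxy)-2-(trimethylsilyl)phenyl trifluoromethanesulfonate; 18 (4S)-4-[4-(tert-butoxycarbonyloxy)phenyl]oxetan-2-one
Product: 20 (2S)-2-[4-(tert-butoxycarbonyloxy)phenyl]-6-geranyl-5,7-bis(methoxymethoxy)chroman-4-one, via aryne 19 (not isolated)
Conditions: CsF (3 equiv), MeCN, 0 °C → rt, slow addition of 11
Reagents that add atoms: none
Why: Proposed new method: fluoride attack on silicon expels triflate and gives the 3-alkoxyaryne 19 (C4a≡C8a); the ring oxygen of 18 adds to C8a, the carbanion thus placed at C4a attacks the adjacent acyl carbon, and the strained acyl–oxygen bond breaks, so the oxetanone is enlarged by two atoms to the pyranone. The closest known reaction types are aryne insertion into the nitrogen–acyl bond of β-lactams (giving 2,3-dihydroquinolin-4-ones) and aryne carbon–oxygen insertion of carboxylic acids (giving ortho-hydroxyaryl ketones); insertion into a lactone acyl–oxygen bond has not been shown. Ring C closes by ring expansion, an intermolecular O-arylation (O1–C8a) followed by an intramolecular 1,3 O→C acyl shift within the aryl–oxonium ion pair (C4–C4a). No stereocenter is formed, and C2 keeps the S configuration of 18 because its C–O bond is never broken. The regioselectivity needed (6-geranyl, not 8-geranyl) is secured by the C5 methoxymethoxy group, whose inductive effect polarises the aryne so that the nucleophile enters at the distal carbon C8a and the carbanion develops next to oxygen at C4a. The chemoselectivity needed, ring oxygen before carbonyl oxygen, is the untested point: it is helped by the weak ester resonance of the strained lactone, a fluoride-opened β-alkoxy acyl fluoride would converge on the same two bonds, and the electron-poor carbonate on ring B holds back benzylic ionisation and decarboxylation of 18.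

**Step 13**
Reactants: 20 (2S)-2-[4-(tert-butoxycarbonyloxy)phenyl]-6-geranyl-5,7-bis(methoxymethoxy)chroman-4-one
Product: 21 bonannione A, (2S)-6-[(2E)-3,7-dimethylocta-2,6-dien-1-yl]-5,7-dihydroxy-2-(4-hydroxyphenyl)chroman-4-one
Conditions: 3 M aq. HCl, MeOH, 50 °C
Reagents that add atoms: none
Why: Acid-catalysed methanolysis cleaves both methoxymethyl acetals and fragments the tert-butyl carbonate (global deprotection) under conditions customary for MOM-protected C-prenylated flavanones, and C2 should not epimerise in acid at this temperature.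

**Compound list**

1 | phloroglucinol | Oc1cc(O)cc(O)c1 | starting material
2 | 5-(triisopropylsilyloxy)benzene-1,3-diol | CC(C)[Si](Oc1cc(O)cc(O)c1)(C(C)C)C(C)C | intermediate
3 | [3,5-bis(methoxymethoxy)phenoxy]triisopropylsilane | COCOc1cc(OCOC)cc(O[Si](C(C)C)(C(C)C)C(C)C)c1 | intermediate
4 | geranyl bromide, (2E)-1-bromo-3,7-dimethylocta-2,6-diene | CC(C)=CCC/C(C)=C/CBr | starting material
5 | [2,6-bis(methoxymethoxy)-4-(triisopropylsilyloxy)phenyl]lithium | [Li]c1c(OCOC)cc(O[Si](C(C)C)(C(C)C)C(C)C)cc1OCOC | intermediate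
6 | {4-[(2E)-3,7-dimethylocta-2,6-dien-1-yl]-3,5-bis(methoxymethoxy)phenoxy}triisopropylsilane | CC(C)=CCC/C(C)=C/Cc1c(OCOC)cc(O[Si](C(C)C)(C(C)C)C(C)C)cc1OCOC | intermediate
7 | 4-geranyl-3,5-bis(methoxymethoxy)phenol | CC(C)=CCC/C(C)=C/Cc1c(OCOC)cc(O)cc1OCOC | intermediate
8 | 2-bromo-4-geranyl-3,5-bis(methoxymethoxy)phenol | CC(C)=CCC/C(C)=C/Cc1c(OCOC)cc(O)c(Br)c1OCOC | intermediate
9 | [2-bromo-4-geranyl-3,5-bis(methoxymethoxy)phenoxy]trimethylsilane | CC(C)=CCC/C(C)=C/Cc1c(OCOC)cc(O[Si](C)(C)C)c(Br)c1OCOC | intermediate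
10 | lithium 4-geranyl-3,5-bis(methoxymethoxy)-2-(trimethylsilyl)phenoxide | CC(C)=CCC/C(C)=C/Cc1c(OCOC)cc([O-])c([Si](C)(C)C)c1OCOC.[Li+] | intermediate
11 | 4-geranyl-3,5-bis(methoxymethoxy)-2-(trimethylsilyl)phenyl trifluoromethanesulfonate | CC(C)=CCC/C(C)=C/Cc1c(OCOC)cc(OS(=O)(=O)C(F)(F)F)c([Si](C)(C)C)c1OCOC | intermediate
12 | 4-hydroxybenzaldehyde | O=Cc1ccc(O)cc1 | starting material
13 | tert-butyl 4-formylphenyl carbonate | CC(C)(C)OC(=O)Oc1ccc(C=O)cc1 | intermediate
14 | tert-butyl 4-[(1S)-1-hydroxybut-3-en-1-yl]phenyl carbonate | C=CC[C@H](O)c1ccc(OC(=O)OC(C)(C)C)cc1 | intermediate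
15 | tert-butyl 4-[(1S)-1-hydroxy-2-(1,2,4-trioxolan-3-yl)ethyl]phenyl carbonate (ozonide, mixture at the trioxolane carbon) | C1(C[C@H](O)c2ccc(OC(=O)OC(C)(C)C)cc2)OCOO1 | intermediate
16 | tert-butyl 4-[(1S)-1-hydroxy-3-oxopropyl]phenyl carbonate | O=CC[C@H](O)c1ccc(OC(=O)OC(C)(C)C)cc1 | intermediate
17 | (3S)-3-[4-(tert-butoxycarbonyloxy)phenyl]-3-hydroxypropanoic acid | OC(=O)C[C@H](O)c1ccc(OC(=O)OC(C)(C)C)cc1 | intermediate
18 | (4S)-4-[4-(tert-butoxycarbonyloxy)phenyl]oxetan-2-one | O=C1C[C@@H](c2ccc(OC(=O)OC(C)(C)C)cc2)O1 | intermediate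
19 | 4-geranyl-3,5-bis(methoxymethoxy)-1,2-didehydrobenzene (aryne) | CC(C)=CCC/C(C)=C/CC1=C(OCOC)C#CC=C1OCOC | intermediate
20 | (2S)-2-[4-(tert-butoxycarbonyloxy)phenyl]-6-geranyl-5,7-bis(methoxymethoxy)chroman-4-one | CC(C)=CCC/C(C)=C/Cc1c(OCOC)cc2c(c1OCOC)C(=O)C[C@@H](c1ccc(OC(=O)OC(C)(C)C)cc1)O2 | intermediate
21 | bonannione A, (2S)-6-geranyl-5,7-dihydroxy-2-(4-hydroxyphenyl)chroman-4-one | CC(C)=CCC/C(C)=C/Cc1c(O)cc2c(c1O)C(=O)C[C@@H](c1ccc(O)cc1)O2 | target

**Step count**

Total: 13 steps. Longest linear sequence: 8 steps (steps 1–6, 12, 13); the lactone branch (steps 7–11) joins at step 12.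

**Steps most likely to fail**

1. Step 12 (proposed new method). What may go wrong:
 - the lactone carbonyl oxygen, not the ring oxygen, may add to the aryne;
 - fluoride may open or eliminate the lactone before it is arylated;
 - basic fluoride may open and reclose ring C of the product, eroding the C2 configuration.

 Fallback by known chemistry, closing ring C stepwise with inversion. It sets out from aldehyde 13 and bromophenol 8 and returns at 20.
 - Keck allylation of 13 with (R)-BINOL/Ti(OiPr)4 and allylSnBu3 should give tert-butyl 4-[(1R)-1-hydroxybut-3-en-1-yl]phenyl carbonate F1.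
 - Silylation (TBSCl, imidazole, DMF) gives tert-butyl 4-[(1R)-1-(tert-butyldimethylsilyloxy)but-3-en-1-yl]phenyl carbonate F2.
 - Oxidative cleavage of the alkene (RuCl3 cat., NaIO4, MeCN/CCl4/H2O) gives (3R)-3-[4-(tert-butoxycarbonyloxy)phenyl]-3-(tert-butyldimethylsilyloxy)propanoic acid F3.
 - Carbodiimide esterification with 8 (EDC, DMAP) gives the 2-bromoaryl ester F4.
 - Bromine–lithium exchange (n-BuLi, THF, −100 °C) triggers an anionic Fries shift of the acyl group to C4a and gives the ortho-hydroxyaryl ketone F5.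
 - HF·pyridine frees the (R)-β-hydroxy ketone F6.
 - Intramolecular Mitsunobu etherification (PPh3, DIAD, THF) closes O1–C2 with inversion and delivers 20 in the S configuration.

2. Step 13. What may go wrong: protic acid may add the 5- or 7-hydroxyl to the proximal geranyl alkene (chroman formation), add methanol to the terminal alkene, or slowly open ring C at C2.

 Fallback by silyl transfer in place of protic acidolysis. It sets out from 20 and returns at 21.
 - TMSOTf with 2,2′-bipyridyl in CH2Cl2 at 0 °C should exchange both aryl methoxymethyl acetals for trimethylsilyl ethers and fragment the tert-butyl carbonate (loss of 2-methylpropene and CO2). This gives (2S)-6-geranyl-5,7-bis(trimethylsilyloxy)-2-[4-(trimethylsilyloxy)phenyl]chroman-4-one F7.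
 - The aryl silyl ethers of F7 are then solvolysed in methanol with a trace of AcOH at rt to give 21, so that free phenols, mineral acid and the geranyl alkenes never meet.

3. Step 5. What may go wrong: a second bromination at the remaining ring position or bromination of the geranyl alkenes, which would also spoil step 6.

 Fallback by carbamate-directed ortho-silylation, with no electrophilic halogen. It sets out from phenol 7 and returns at 11, bypassing steps 5 and 6.
 - Carbamoylation (Et2NCOCl, K2CO3, MeCN) gives 4-geranyl-3,5-bis(methoxymethoxy)phenyl N,N-diethylcarbamate F8.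
 - Directed ortho-lithiation (s-BuLi, TMEDA, THF, −78 °C) with TMSCl quench gives 4-geranyl-3,5-bis(methoxymethoxy)-2-(trimethylsilyl)phenyl N,N-diethylcarbamate F9.
 - LiAlH4 in THF cleaves the carbamate to 4-geranyl-3,5-bis(methoxymethoxy)-2-(trimethylsilyl)phenol F10.
 - Triflation (NaH, PhNTf2, THF) gives 11.

**Further compounds**

F1 | step 12 | tert-butyl 4-[(1R)-1-hydroxybut-3-en-1-yl]phenyl carbonate | C=CC[C@@H](O)c1ccc(OC(=O)OC(C)(C)C)cc1
F2 | step 12 | tert-butyl 4-[(1R)-1-(tert-butyldimethylsilyloxy)but-3-en-1-yl]phenyl carbonate | C=CC[C@@H](O[Si](C)(C)C(C)(C)C)c1ccc(OC(=O)OC(C)(C)C)cc1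
F3 | step 12 | (3R)-3-[4-(tert-butoxycarbonyloxy)phenyl]-3-(tert-butyldimethylsilyloxy)propanoic acid | OC(=O)C[C@@H](O[Si](C)(C)C(C)(C)C)c1ccc(OC(=O)OC(C)(C)C)cc1
F4 | step 12 | 2-bromo-4-geranyl-3,5-bis(methoxymethoxy)phenyl (3R)-3-[4-(tert-butoxycarbonyloxy)phenyl]-3-(tert-butyldimethylsilyloxy)propanoate | CC(C)=CCC/C(C)=C/Cc1c(OCOC)cc(OC(=O)C[C@@H](O[Si](C)(C)C(C)(C)C)c2ccc(OC(=O)OC(C)(C)C)cc2)c(Br)c1OCOC
F5 | step 12 | tert-butyl 4-[(1R)-1-(tert-butyldimethylsilyloxy)-3-[3-geranyl-6-hydroxy-2,4-bis(methoxymethoxy)phenyl]-3-oxopropyl]phenyl carbonate | CC(C)=CCC/C(C)=C/Cc1c(OCOC)cc(O)c(C(=O)C[C@@H](O[Si](C)(C)C(C)(C)C)c2ccc(OC(=O)OC(C)(C)C)cc2)c1OCOC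
F6 | step 12 | tert-butyl 4-[(1R)-3-[3-geranyl-6-hydroxy-2,4-bis(methoxymethoxy)phenyl]-1-hydroxy-3-oxopropyl]phenyl carbonate | CC(C)=CCC/C(C)=C/Cc1c(OCOC)cc(O)c(C(=O)C[C@@H](O)c2ccc(OC(=O)OC(C)(C)C)cc2)c1OCOC
F7 | step 13 | (2S)-6-geranyl-5,7-bis(trimethylsilyloxy)-2-[4-(trimethylsilyloxy)phenyl]chroman-4-one | CC(C)=CCC/C(C)=C/Cc1c(O[Si](C)(C)C)cc2c(c1O[Si](C)(C)C)C(=O)C[C@@H](c1ccc(O[Si](C)(C)C)cc1)O2
F8 | step 5 | 4-geranyl-3,5-bis(methoxymethoxy)phenyl N,N-diethylcarbamate | CC(C)=CCC/C(C)=C/Cc1c(OCOC)cc(OC(=O)N(CC)CC)cc1OCOC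
F9 | step 5 | 4-geranyl-3,5-bis(methoxymethoxy)-2-(trimethylsilyl)phenyl N,N-diethylcarbamate | CC(C)=CCC/C(C)=C/Cc1c(OCOC)cc(OC(=O)N(CC)CC)c([Si](C)(C)C)c1OCOC
F10 | step 5 | 4-geranyl-3,5-bis(methoxymethoxy)-2-(trimethylsilyl)phenol | CC(C)=CCC/C(C)=C/Cc1c(OCOC)cc(O)c([Si](C)(C)C)c1OCOC
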